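Ring A (the alkynyl cyclohexene: C1 gem-dimethyl, C3 carbinol, C5=C6 olefin with the alkyne on C6) is read as a [4+2] adduct. A 2-silyloxy-diene supplies C4–C5–C6–C1 and methyl vinyl ketone supplies C2–C3, so one acid-catalysed annulation forms C1–C2 and C3–C4 and leaves a silyl enol ether at C5=C6, later exchanged for the alkyne through the enol nonaflate. The acetyl group becomes the C3 hydroxyl by Baeyer–Villiger oxidation. Because the triol ring B is the same ring in the mirror-image C3 series, the adduct is made racemic and divided by a lipase in two passes; both antipodes are used. Sonogashira, Horner–Wadsworth–Emmons, alkyne-lactonisation and Stille steps assemble the polyene butenolide.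

Key step: step 3

Assumption: by CIP analysis ring B is (3R,5S,6S) in the ring locants above and so derives from the (S)-antipode of the ring-A building block; the lipase is assumed to hydrolyse the (R)-acetate faster, as the empirical rule for secondary alcohols predicts when the CMe2 side is the large group.

Step 1
Reactants: 1 2-methylpentan-3-one
Product: 2 2,4-dimethylpent-1-en-3-one
Conditions: (CH2O)n, i-Pr2NH2+ CF3CO2−, CF3CO2H (cat.), THF, reflux
Reagents that add atoms: paraformaldehyde (as formaldehyde) C=O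
Why: Mannich-type α-methylenation, in which only the ethyl-side aminomethyl adduct can eliminate the amine (the isopropyl-side adduct has no α-hydrogen and reverts), so a single enone should result.

Step 2
Reactants: 2 2,4-dimethylpent-1-en-3-one
Product: 3 tert-butyl[(2,4-dimethylpenta-1,3-dien-3-yl)oxy]dimethylsilane
Conditions: t-BuMe2SiOTf, Et3N, CH2Cl2, 0 °C → rt
Reagents that add atoms: tert-butyldimethylsilyl triflate CC(C)(C)[Si](C)(C)OS(=O)(=O)C(F)(F)F
Why: Soft enolisation and O-silylation of an enone at its only enolisable position (the isopropyl methine), the standard entry to 2-silyloxy-1,3-dienes.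

Step 3
Reactants: 3 tert-butyl[(2,4-dimethylpenta-1,3-dien-3-yl)oxy]dimethylsilane; 4 but-3-en-2-one (methyl vinyl ketone)
Product: 6 1-{4-[(tert-butyldimethylsilyl)oxy]-3,5,5-trimethylcyclohex-3-en-1-yl}ethan-1-one (racemic), via open-chain Mukaiyama–Michael adduct 5 (not isolated)
Conditions: HN(SO2CF3)2 (3 mol %), CH2Cl2, −78 → −30 °C; Et3N quench
Reagents that add atoms: none
Why: Catalytic HN(SO2CF3)2 protodesilylates a little of 3 to give t-BuMe2SiN(SO2CF3)2, which activates 4 at oxygen; the fully substituted enol-ether carbon of 3 (the future C1 of ring A) adds to the CH2 terminus of 4 (bond C1–C2, quaternary centre) to give 5, and re-silylation of the isopropenyl ketone oxygen of 5 lets its new silyl enol ether carbon (future C3) add to the methylene terminus C4 (bond C3–C4), releasing the silyl cation again. The closest known reaction type is the acid-catalysed Diels–Alder reaction of 2-silyloxy-1,3-dienes with enones in its stepwise double Mukaiyama–Michael form, which is expected here because the cis-methyl group on C1 disfavours a concerted s-cis transition state. The one ring closes by a 6-endo-trig (enol-exo) Michael addition. The only new stereocentre, C3, is formed without control and on purpose as the racemate, because ring A needs the (R)- and ring B the (S)-antipode, and steps 6 and 7 divide them. The selectivity that matters is regiochemical (acetyl on C3, para to the silyloxy carbon C6, and six-ring rather than cyclobutane closure): the silyloxy group makes C1 the only nucleophilic terminus despite its two methyl groups, the activated enone accepts the second addition only at C4, and the quaternary C1 confines the enol ether, and later the alkyne-bearing double bond, to C5=C6.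

Step 4
Reactants: 6 1-{4-[(tert-butyldimethylsilyl)oxy]-3,5,5-trimethylcyclohex-3-en-1-yl}ethan-1-one (racemic)
Product: 7 4-acetyl-2,6,6-trimethylcyclohex-1-en-1-yl nonafluorobutane-1-sulfonate (racemic)
Conditions: n-C4F9SO2F, n-Bu4NF (cat.), THF, 0 °C → rt
Reagents that add atoms: nonafluorobutane-1-sulfonyl fluoride O=S(=O)(F)C(F)(F)C(F)(F)C(F)(F)C(F)(F)F
Why: Fluoride-catalysed exchange of an enol silyl ether for an enol nonaflate (desilylation to the enolate, O-sulfonylation, fluoride released again), in which the low steady-state enolate concentration should keep proton transfer from the acetyl group from competing and the quaternary C1 leaves no other enol position.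

Step 5
Reactants: 7 4-acetyl-2,6,6-trimethylcyclohex-1-en-1-yl nonafluorobutane-1-sulfonate (racemic)
Product: 8 3,5,5-trimethyl-4-{[(nonafluorobutyl)sulfonyl]oxy}cyclohex-3-en-1-yl acetate (racemic)
Conditions: mCPBA, CF3CO2H (cat.), CH2Cl2, 0 °C → rt, dark
Reagents that add atoms: 3-chloroperbenzoic acid OOC(=O)c1cccc(Cl)c1
Why: Baeyer–Villiger oxidation of a methyl sec-alkyl ketone, in which the ring carbon migrates in preference to methyl and the strongly electron-poor enol-sulfonate double bond should resist epoxidation.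

Step 6
Reactants: 8 3,5,5-trimethyl-4-{[(nonafluorobutyl)sulfonyl]oxy}cyclohex-3-en-1-yl acetate (racemic)
Product: 9 (4R)-4-hydroxy-2,6,6-trimethylcyclohex-1-en-1-yl nonafluorobutane-1-sulfonate
Conditions: Burkholderia cepacia lipase (a triacylglycerol lipase, immobilised), phosphate buffer pH 7/t-BuOMe, 30 °C, stopped short of half conversion; chromatography (the ester fraction is kept for step 7)
Reagents that add atoms: none
Why: Enzymatic kinetic resolution by enantioselective ester hydrolysis with a triacylglycerol lipase, which should cleave the (R)-acetate faster, so that stopping short of half conversion should give the alcohol in high enantiomeric purity and thereby assign C3 of ring A.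

Step 7
Reactants: 8 3,5,5-trimethyl-4-{[(nonafluorobutyl)sulfonyl]oxy}cyclohex-3-en-1-yl acetate (the ester fraction recovered from step 6, enriched in the S enantiomer)
Product: 10 (1S)-3,5,5-trimethyl-4-{[(nonafluorobutyl)sulfonyl]oxy}cyclohex-3-en-1-yl acetate
Conditions: the same immobilised Burkholderia cepacia lipase, phosphate buffer pH 7/t-BuOMe, 30 °C, continued until chiral HPLC shows no (R)-ester left; chromatography
Reagents that add atoms: none
Why: Second pass of the same enzymatic kinetic resolution, in which hydrolysis carried beyond half conversion should remove the remaining fast-reacting (R)-acetate as the alcohol and leave the unreacted ester as the (S)-enantiomer, which assigns C3 of ring B, so that no antipode is discarded.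

Step 8
Reactants: 11 (2E)-3-methylpent-2-en-4-yn-1-ol
Product: 12 (3E)-5-bromo-3-methylpent-3-en-1-yne
Conditions: PBr3, pyridine (cat.), Et2O, −10 → 0 °C
Reagents that add atoms: phosphorus tribromide BrP(Br)Br
Why: SN2 bromination of a primary allylic alcohol, which at low temperature should keep both the position and the E geometry of the double bond.

Step 9
Reactants: 12 (3E)-5-bromo-3-methylpent-3-en-1-yne
Product: 13 diethyl [(2E)-3-methylpent-2-en-4-yn-1-yl]phosphonate
Conditions: P(OEt)3, neat, 100 °C
Reagents that add atoms: triethyl phosphite CCOP(OCC)OCC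
Why: Michaelis–Arbuzov reaction of a primary allylic bromide, with no change at the E double bond.

Step 10
Reactants: 9 (4R)-4-hydroxy-2,6,6-trimethylcyclohex-1-en-1-yl nonafluorobutane-1-sulfonate; 13 diethyl [(2E)-3-methylpent-2-en-4-yn-1-yl]phosphonate
Product: 14 diethyl {(2E)-5-[(4R)-4-hydroxy-2,6,6-trimethylcyclohex-1-en-1-yl]-3-methylpent-2-en-4-yn-1-yl}phosphonate
Conditions: Pd(PPh3)4 (5 mol %), CuI (10 mol %), i-Pr2NH, DMF, rt → 45 °C
Reagents that add atoms: none
Why: Sonogashira coupling of an alkenyl nonaflate with a terminal alkyne replaces the C6 oxygen by the alkyne with the C5=C6 double bond already in place, and neither the C3 stereocentre nor the E double bond of 13 is touched.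

Step 11
Reactants: 11 (2E)-3-methylpent-2-en-4-yn-1-ol
Product: 16 (2E,4E)-5-methylhepta-2,4-dien-6-ynal, via (2E)-3-methylpent-2-en-4-ynal 15 (not isolated)
Conditions: MnO2, CH2Cl2, rt; filtration; then Ph3P=CHCHO, toluene, 70 °C
Reagents that add atoms: (triphenylphosphoranylidene)acetaldehyde O=CC=P(c1ccccc1)(c1ccccc1)c1ccccc1
Why: Allylic oxidation followed, without isolating the volatile aldehyde, by a Wittig reaction with a stabilised ylide, which should give the new double bond E.

Step 12
Reactants: 14 diethyl {(2E)-5-[(4R)-4-hydroxy-2,6,6-trimethylcyclohex-1-en-1-yl]-3-methylpent-2-en-4-yn-1-yl}phosphonate; 16 (2E,4E)-5-methylhepta-2,4-dien-6-ynal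
Product: 17 (1R)-4-[(3E,5E,7E,9E)-3,10-dimethyldodeca-3,5,7,9-tetraene-1,11-diyn-1-yl]-3,5,5-trimethylcyclohex-3-en-1-ol
Conditions: NaN(SiMe3)2 (2.1 equiv), THF, −78 °C; then 16, −78 → 0 °C, dark
Reagents that add atoms: none
Why: Horner–Wadsworth–Emmons olefination with an allylic phosphonate anion should give the new disubstituted double bond E, while generating the anion at −78 °C and trapping it at once should keep the E geometry of the adjacent methyl-bearing enyne double bond (the second equivalent of base holds the C3 hydroxyl as its alkoxide).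

Step 13
Reactants: 18 prop-2-ynoic acid (propiolic acid)
Product: 19 (2E)-2,3-dibromoprop-2-enoic acid
Conditions: Br2, CHCl3, 0 °C → rt, dark
Reagents that add atoms: bromine BrBr
Why: Anti addition of bromine to the alkyne places the 3-bromine cis to the carboxyl group, as the later lactonisation requires.

Step 14
Reactants: 17 (1R)-4-[(3E,5E,7E,9E)-3,10-dimethyldodeca-3,5,7,9-tetraene-1,11-diyn-1-yl]-3,5,5-trimethylcyclohex-3-en-1-ol; 19 (2E)-2,3-dibromoprop-2-enoic acid
Product: 21 (5Z)-3-bromo-5-{(2E,4E,6E,8E)-11-[(4R)-4-hydroxy-2,6,6-trimethylcyclohex-1-en-1-yl]-2,9-dimethylundeca-2,4,6,8-tetraen-10-yn-1-ylidene}furan-2(5H)-one, via 2-bromo-enynoic acid 20 (not isolated)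
Conditions: Pd(PPh3)4 (5 mol %), CuI (10 mol %), Et3N, MeCN, rt, dark
Reagents that add atoms: none
Why: Tandem Sonogashira coupling and 5-exo-dig lactonisation of a 3-halopropenoic acid whose halogen is cis to the carboxyl group: the more reactive β C–Br bond couples, the carboxylate then adds anti across the metal-activated alkyne to give the Z-ylidene butenolide, and the α-bromine is kept for step 19.

Step 15
Reactants: 10 (1S)-3,5,5-trimethyl-4-{[(nonafluorobutyl)sulfonyl]oxy}cyclohex-3-en-1-yl acetate; 22 ethynyltrimethylsilane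
Product: 24 (1S)-4-ethynyl-3,5,5-trimethylcyclohex-3-en-1-ol, via silylated enyne acetate 23 (not isolated)
Conditions: Pd(PPh3)2Cl2 (5 mol %), CuI (10 mol %), Et3N, DMF, 50 °C; then MeOH, K2CO3, rt
Reagents that add atoms: none
Why: Sonogashira coupling of the alkenyl nonaflate, followed in the same flask by methanolysis that removes both the C-silyl group and the acetate, leaves C3 untouched.

Step 16
Reactants: 24 (1S)-4-ethynyl-3,5,5-trimethylcyclohex-3-en-1-ol
Product: 25 (1R,3R,6R)-6-ethynyl-1,5,5-trimethyl-7-oxabicyclo[4.1.0]heptan-3-ol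
Conditions: VO(acac)2 (5 mol %), t-BuOOH, CH2Cl2, 0 °C → rt
Reagents that add atoms: tert-butyl hydroperoxide CC(C)(C)OO
Why: Hydroxyl-directed vanadium-catalysed epoxidation of a cyclic homoallylic alcohol delivers oxygen to the face of C5=C6 syn to the C3 hydroxyl, which sets C5 and C6 relative to C3 and leaves the alkyne alone.

Step 17
Reactants: 25 (1R,3R,6R)-6-ethynyl-1,5,5-trimethyl-7-oxabicyclo[4.1.0]heptan-3-ol
Product: 26 (1R,2S,4R)-1-ethynyl-2,6,6-trimethylcyclohexane-1,2,4-triol
Conditions: HClO4 (cat.), THF/H2O, 0 °C → rt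
Reagents that add atoms: water O
Why: Acid-catalysed epoxide hydrolysis in which water should enter anti at C5 with inversion (C6 is neopentyl and carries the inductively withdrawing alkyne), giving the trans-5,6-diol with the C6 oxygen retained syn to the C3 hydroxyl.

Step 18
Reactants: 26 (1R,2S,4R)-1-ethynyl-2,6,6-trimethylcyclohexane-1,2,4-triol
Product: 27 (1S,2S,4R)-2,6,6-trimethyl-1-[(E)-2-(tributylstannyl)ethenyl]cyclohexane-1,2,4-triol
Conditions: n-Bu3SnH, Pd(PPh3)2Cl2 (3 mol %), THF, 0 °C → rt
Reagents that add atoms: tributyltin hydride CCCC[SnH](CCCC)CCCC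
Why: Palladium-catalysed syn-hydrostannylation of a terminal alkyne, in which the quaternary carbinol should send tin to the terminal carbon and so give the E-alkenylstannane.

Step 19
Reactants: 21 (5Z)-3-bromo-5-{(2E,4E,6E,8E)-11-[(4R)-4-hydroxy-2,6,6-trimethylcyclohex-1-en-1-yl]-2,9-dimethylundeca-2,4,6,8-tetraen-10-yn-1-ylidene}furan-2(5H)-one; 27 (1S,2S,4R)-2,6,6-trimethyl-1-[(E)-2-(tributylstannyl)ethenyl]cyclohexane-1,2,4-triol
Product: 28 (5Z)-5-{(2E,4E,6E,8E)-11-[(4R)-4-hydroxy-2,6,6-trimethylcyclohex-1-en-1-yl]-2,9-dimethylundeca-2,4,6,8-tetraen-10-yn-1-ylidene}-3-{(E)-2-[(1S,2S,4R)-1,2,4-trihydroxy-2,6,6-trimethylcyclohexyl]ethenyl}furan-2(5H)-one (target)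
Conditions: Pd2(dba)3 (5 mol %), AsPh3 (40 mol %), N-methylpyrrolidone, 40 °C, dark
Reagents that add atoms: none
Why: Stille coupling of the α-bromobutenolide with the alkenylstannane proceeds with retention of the E geometry under neutral conditions that should tolerate the four free hydroxyl groups, the butenolide and the E-enyne.

Compound list
1 | 2-methylpentan-3-one | CCC(=O)C(C)C | starting material
2 | 2,4-dimethylpent-1-en-3-one | C=C(C)C(=O)C(C)C | intermediate
3 | tert-butyl[(2,4-dimethylpenta-1,3-dien-3-yl)oxy]dimethylsilane | C=C(C)C(O[Si](C)(C)C(C)(C)C)=C(C)C | intermediate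
4 | but-3-en-2-one (methyl vinyl ketone) | C=CC(C)=O | starting material
5 | 7-[(tert-butyldimethylsilyl)oxy]-2,4,4-trimethylocta-1,6-dien-3-one (open-chain Mukaiyama–Michael adduct, not isolated) | C=C(C)C(=O)C(C)(C)CC=C(C)O[Si](C)(C)C(C)(C)C | intermediate
6 | 1-{4-[(tert-butyldimethylsilyl)oxy]-3,5,5-trimethylcyclohex-3-en-1-yl}ethan-1-one (racemic) | CC1=C(O[Si](C)(C)C(C)(C)C)C(C)(C)CC(C(C)=O)C1 | intermediate
7 | 4-acetyl-2,6,6-trimethylcyclohex-1-en-1-yl nonafluorobutane-1-sulfonate (racemic) | CC1=C(OS(=O)(=O)C(F)(F)C(F)(F)C(F)(F)C(F)(F)F)C(C)(C)CC(C(C)=O)C1 | intermediate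
8 | 3,5,5-trimethyl-4-{[(nonafluorobutyl)sulfonyl]oxy}cyclohex-3-en-1-yl acetate (racemic) | CC1=C(OS(=O)(=O)C(F)(F)C(F)(F)C(F)(F)C(F)(F)F)C(C)(C)CC(OC(C)=O)C1 | intermediate
9 | (4R)-4-hydroxy-2,6,6-trimethylcyclohex-1-en-1-yl nonafluorobutane-1-sulfonate | CC1=C(OS(=O)(=O)C(F)(F)C(F)(F)C(F)(F)C(F)(F)F)C(C)(C)C[C@H](O)C1 | intermediate
10 | (1S)-3,5,5-trimethyl-4-{[(nonafluorobutyl)sulfonyl]oxy}cyclohex-3-en-1-yl acetate | CC1=C(OS(=O)(=O)C(F)(F)C(F)(F)C(F)(F)C(F)(F)F)C(C)(C)C[C@@H](OC(C)=O)C1 | intermediate
11 | (2E)-3-methylpent-2-en-4-yn-1-ol | C#C/C(C)=C/CO | starting material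
12 | (3E)-5-bromo-3-methylpent-3-en-1-yne | C#C/C(C)=C/CBr | intermediate
13 | diethyl [(2E)-3-methylpent-2-en-4-yn-1-yl]phosphonate | C#C/C(C)=C/CP(=O)(OCC)OCC | intermediate
14 | diethyl {(2E)-5-[(4R)-4-hydroxy-2,6,6-trimethylcyclohex-1-en-1-yl]-3-methylpent-2-en-4-yn-1-yl}phosphonate | CC1=C(C#C/C(C)=C/CP(=O)(OCC)OCC)C(C)(C)C[C@H](O)C1 | intermediate
15 | (2E)-3-methylpent-2-en-4-ynal (not isolated) | C#C/C(C)=C/C=O | intermediate
16 | (2E,4E)-5-methylhepta-2,4-dien-6-ynal | C#C/C(C)=C/C=C/C=O | intermediate
17 | (1R)-4-[(3E,5E,7E,9E)-3,10-dimethyldodeca-3,5,7,9-tetraene-1,11-diyn-1-yl]-3,5,5-trimethylcyclohex-3-en-1-ol | CC1=C(C#C/C(C)=C/C=C/C=C/C=C(C)/C#C)C(C)(C)C[C@H](O)C1 | intermediate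
18 | prop-2-ynoic acid | C#CC(=O)O | starting material
19 | (2E)-2,3-dibromoprop-2-enoic acid | OC(=O)/C(Br)=C\Br | intermediate
20 | (2E,6E,8E,10E,12E)-2-bromo-15-[(4R)-4-hydroxy-2,6,6-trimethylcyclohex-1-en-1-yl]-6,13-dimethylpentadeca-2,6,8,10,12-pentaene-4,14-diynoic acid (not isolated) | CC1=C(C#C/C(C)=C/C=C/C=C/C=C(C)/C#C/C=C(/Br)C(O)=O)C(C)(C)C[C@H](O)C1 | intermediate
21 | (5Z)-3-bromo-5-{(2E,4E,6E,8E)-11-[(4R)-4-hydroxy-2,6,6-trimethylcyclohex-1-en-1-yl]-2,9-dimethylundeca-2,4,6,8-tetraen-10-yn-1-ylidene}furan-2(5H)-one | CC1=C(C#C/C(C)=C/C=C/C=C/C=C(C)/C=C2C=C(Br)C(=O)O/2)C(C)(C)C[C@H](O)C1 | intermediate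
22 | ethynyltrimethylsilane | C#C[Si](C)(C)C | starting material
23 | (1S)-3,5,5-trimethyl-4-[(trimethylsilyl)ethynyl]cyclohex-3-en-1-yl acetate (not isolated) | CC1=C(C#C[Si](C)(C)C)C(C)(C)C[C@@H](OC(C)=O)C1 | intermediate
24 | (1S)-4-ethynyl-3,5,5-trimethylcyclohex-3-en-1-ol | CC1=C(C#C)C(C)(C)C[C@@H](O)C1 | intermediate
25 | (1R,3R,6R)-6-ethynyl-1,5,5-trimethyl-7-oxabicyclo[4.1.0]heptan-3-ol | C#C[C@@]12O[C@]1(C)C[C@H](O)CC2(C)C | intermediate
26 | (1R,2S,4R)-1-ethynyl-2,6,6-trimethylcyclohexane-1,2,4-triol | C#C[C@]1(O)C(C)(C)C[C@@H](O)C[C@]1(C)O | intermediate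
27 | (1S,2S,4R)-2,6,6-trimethyl-1-[(E)-2-(tributylstannyl)ethenyl]cyclohexane-1,2,4-triol | CCCC[Sn](CCCC)(CCCC)/C=C/[C@]1(O)C(C)(C)C[C@@H](O)C[C@]1(C)O | intermediate
28 | (5Z)-5-{(2E,4E,6E,8E)-11-[(4R)-4-hydroxy-2,6,6-trimethylcyclohex-1-en-1-yl]-2,9-dimethylundeca-2,4,6,8-tetraen-10-yn-1-ylidene}-3-{(E)-2-[(1S,2S,4R)-1,2,4-trihydroxy-2,6,6-trimethylcyclohexyl]ethenyl}furan-2(5H)-one | CC1=C(C#C/C(C)=C/C=C/C=C/C=C(C)/C=C2C=C(/C=C/[C@]3(O)C(C)(C)C[C@@H](O)C[C@]3(C)O)C(=O)O/2)C(C)(C)C[C@H](O)C1 | target

Total step count: 19. Longest linear sequence: 11 steps (steps 1–5, 7 and 15–19; the ring-A arm, steps 1–6, 10, 12, 14 and 19, is 10).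

Steps most likely to fail

Step 3 (key step). The cascade may stop after the first conjugate addition, or the diene may be protodesilylated faster than it adds, so that little ring is formed. The fallback keeps the same two bonds but makes them by an anionic double Michael addition. It sets out from 2: LiN(i-Pr)2 in THF at −78 °C gives the cross-conjugated lithium dienolate, whose tertiary carbon adds to methyl acrylate. The ester enolate then closes onto the isopropenyl ketone (6-endo), and the resulting ring enolate is quenched with n-C4F9SO2F to give methyl 3,5,5-trimethyl-4-{[(nonafluorobutyl)sulfonyl]oxy}cyclohex-3-ene-1-carboxylate F1. Treatment with MeNHOMe·HCl and i-PrMgCl gives N-methoxy-N,3,5,5-tetramethyl-4-{[(nonafluorobutyl)sulfonyl]oxy}cyclohex-3-ene-1-carboxamide F2, and MeMgBr at 0 °C converts it into the methyl ketone, which is 7. This detour also by-passes step 4.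

Step 4. Proton transfer from the acetyl methyl group to the fluoride-released enolate may outrun sulfonylation, so that the sulfonyl group is delivered to the wrong enolate or aldol condensation sets in. The fallback masks the ketone before the exchange and sets out from 6. Aprotic ketalisation (1,2-bis(trimethylsilyloxy)ethane, Me3SiOTf cat., CH2Cl2, −78 °C) gives tert-butyldimethyl{[2,6,6-trimethyl-4-(2-methyl-1,3-dioxolan-2-yl)cyclohex-1-en-1-yl]oxy}silane F3. The same fluoride-catalysed nonaflation then gives 2,6,6-trimethyl-4-(2-methyl-1,3-dioxolan-2-yl)cyclohex-1-en-1-yl nonafluorobutane-1-sulfonate F4, and mild hydrolysis (pyridinium p-toluenesulfonate, wet acetone) returns to 7.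

Step 17. Water may enter at the propargylic carbon C6 instead of C5, or ionisation at C6 may precede attack, which would give the diastereomeric diol.

Further compounds
F1 | step 3 | methyl 3,5,5-trimethyl-4-{[(nonafluorobutyl)sulfonyl]oxy}cyclohex-3-ene-1-carboxylate (racemic) | CC1=C(OS(=O)(=O)C(F)(F)C(F)(F)C(F)(F)C(F)(F)F)C(C)(C)CC(C(=O)OC)C1
F2 | step 3 | N-methoxy-N,3,5,5-tetramethyl-4-{[(nonafluorobutyl)sulfonyl]oxy}cyclohex-3-ene-1-carboxamide (racemic) | CC1=C(OS(=O)(=O)C(F)(F)C(F)(F)C(F)(F)C(F)(F)F)C(C)(C)CC(C(=O)N(C)OC)C1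
F3 | step 4 | tert-butyldimethyl{[2,6,6-trimethyl-4-(2-methyl-1,3-dioxolan-2-yl)cyclohex-1-en-1-yl]oxy}silane (racemic) | CC1=C(O[Si](C)(C)C(C)(C)C)C(C)(C)CC(C2(C)OCCO2)C1
F4 | step 4 | 2,6,6-trimethyl-4-(2-methyl-1,3-dioxolan-2-yl)cyclohex-1-en-1-yl nonafluorobutane-1-sulfonate (racemic) | CC1=C(OS(=O)(=O)C(F)(F)C(F)(F)C(F)(F)C(F)(F)F)C(C)(C)CC(C2(C)OCCO2)C1
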